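The γ-lactone is read as the Baeyer–Villiger product of a 2,2-disubstituted cyclobutanone. The bond between its quaternary carbon C5 and ring methylene C4 is read as the bond made when a cyclopropane enlarges. The key step exploits the vicinal pair C1'–OH/C5–O. The C1' hydroxyl of a cyclopropylidene allylic alcohol steers a Katsuki–Sharpless epoxidation onto the strained tetrasubstituted alkene, and the oxaspiropentane collapses in the same flask by 1,2-shift of a cyclopropane CH2 onto C5. One operation closes the four-membered ring, sets the quaternary stereocentre and frees the carbinol. The precursor is the (R)-allylic alcohol of the furanoterpenoid chain that ends in C(CH3)=cyclopropylidene.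

Key step: step 8

Assumption: 3-(triphenyl-λ5-phosphanylidene)butan-2-one and (1-ethoxycyclopropoxy)trimethylsilane are taken as catalogue reagents, and t-BuOOH is used as an anhydrous solution in decane.

Step 1
Reactants: 1 furan-3-ylmethanol
Product: 2 3-(chloromethyl)furan
Conditions: SOCl2, pyridine, Et2O, 0 °C
Reagents that add atoms: thionyl chloride, O=S(Cl)Cl
Why: Chlorodehydroxylation of a primary heterobenzylic alcohol through its chlorosulfite, with pyridine taking up the acid so that the furan is not exposed to HCl.

Step 2
Reactants: 2 3-(chloromethyl)furan; 3 geranyl chloride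
Product: 5 dendrolasin, via furylmethyl Grignard reagent 4 (not isolated)
Conditions: Mg, THF, 0 °C to rt; then 3, Li2CuCl4 (cat.), THF, 0 °C
Reagents that add atoms: none
Why: Copper-catalysed Grignard/allylic halide cross-coupling (Kochi type) should substitute the primary CH2Cl terminus directly, keeping the E-alkene and suppressing reaction through C2 of the furan.

Step 3
Reactants: 5 dendrolasin
Product: 6 neotorreyol, (2E,6E)-9-(furan-3-yl)-2,6-dimethylnona-2,6-dien-1-ol
Conditions: SeO2 (cat.), t-BuOOH, CH2Cl2, 0 °C to rt
Reagents that add atoms: selenium dioxide (catalytic oxygen carrier), O=[Se]=O; tert-butyl hydroperoxide (terminal oxygen source), CC(C)(C)OO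
Why: Catalytic SeO2 allylic oxidation (ene reaction, then [2,3]-sigmatropic shift) should prefer the least hindered terminal isopropylidene unit and, through its cyclic transition state, hydroxylate only the methyl group trans to the chain, giving the E-allylic alcohol.

Step 4
Reactants: 6 neotorreyol
Product: 7 3-[(3E,7E)-9-bromo-4,8-dimethylnona-3,7-dien-1-yl]furan
Conditions: CBr4, PPh3, CH2Cl2, 0 °C
Reagents that add atoms: carbon tetrabromide, BrC(Br)(Br)Br
Why: The Appel reaction converts the primary allylic alcohol by SN2 under neutral conditions, so neither allylic transposition, E/Z erosion nor acid damage to the furan is expected.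

Step 5
Reactants: 8 (1-ethoxycyclopropoxy)trimethylsilane; 9 3-(triphenyl-λ5-phosphanylidene)butan-2-one
Product: 11 3-cyclopropylidenebutan-2-one, via cyclopropanone 10 (not isolated)
Conditions: PhCO2H (10 mol %), toluene, 90 °C
Reagents that add atoms: none
Why: This is a Wittig olefination of a cyclopropanone hemiacetal derivative with a stabilised ylide, in which acid catalysis releases the exceptionally electrophilic cyclopropanone that even an acyl-stabilised ylide should capture.

Step 6
Reactants: 11 3-cyclopropylidenebutan-2-one; 7 3-[(3E,7E)-9-bromo-4,8-dimethylnona-3,7-dien-1-yl]furan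
Product: 13 (6E,10E)-2-cyclopropylidene-13-(furan-3-yl)-6,10-dimethyltrideca-6,10-dien-3-one, via lithium enolate 12 (not isolated)
Conditions: LDA, THF, −78 °C (11 added slowly to the base); then 7, DMPU, −78 to −30 °C
Reagents that add atoms: none
Why: In this kinetic enolate alkylation the acetyl CH3 is the only acidic site (the other α-carbon is fully substituted and γ-deprotonation would build a cyclopropene-like dienolate), and the primary allylic bromide is a fast SN2 partner.

Step 7
Reactants: 13 (6E,10E)-2-cyclopropylidene-13-(furan-3-yl)-6,10-dimethyltrideca-6,10-dien-3-one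
Product: 14 (3R,6E,10E)-2-cyclopropylidene-13-(furan-3-yl)-6,10-dimethyltrideca-6,10-dien-3-ol
Conditions: (S)-Me-CBS (0.2 equiv), catecholborane, toluene, −78 °C
Reagents that add atoms: none
Why: In the Corey–Bakshi–Shibata reduction the fully substituted alkenyl group acts as the large and the CH2 chain as the small substituent, so the (S)-catalyst should deliver hydride to the face that gives the (R)-carbinol, while catecholborane at −78 °C leaves all C=C bonds untouched.

Step 8
Reactants: 14 (3R,6E,10E)-2-cyclopropylidene-13-(furan-3-yl)-6,10-dimethyltrideca-6,10-dien-3-ol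
Product: 16 (2S)-2-[(1R,4E,8E)-11-(furan-3-yl)-1-hydroxy-4,8-dimethylundeca-4,8-dien-1-yl]-2-methylcyclobutan-1-one, via oxaspiropentane 15 (not isolated)
Conditions: Ti(OiPr)4 (0.2 equiv), D-(−)-DIPT (0.24 equiv), t-BuOOH (1.5 equiv), 4 Å MS, CH2Cl2, −20 °C
Reagents that add atoms: tert-butyl hydroperoxide, CC(C)(C)OO
Why: The (R)-carbinol binds to the Ti(IV)–D-(−)-tartrate complex, which transfers the peroxide oxygen to the cyclopropylidene C=C (Katsuki–Sharpless epoxidation; the three-membered ring closes by concerted syn oxygen transfer) to give oxaspiropentane 15. Under the Lewis-acidic titanium the C–O bond at the methyl-bearing carbon ionises, because only this cleavage gives a cyclopropylcarbinyl-type cation pushed by the cyclopropanolate oxygen, and a ring CH2 shifts onto that carbon, so the four-membered ring closes by a semipinacol 3→4 ring enlargement (σ-bond migration, not a Baldwin-type closure) that forms the quaternary carbon–CH2 bond and releases the strain of both small rings. The closest known reaction type is the tandem asymmetric epoxidation/enantiospecific ring expansion of 2-cyclopropylidene alcohols to 2,2-disubstituted cyclobutanones. The new quaternary centre is controlled by two elements: the face of oxygen delivery, where the tartrate rule for D-(−)-DIPT and the erythro preference of the (R)-alcohol (A1,2 strain with the vinylic methyl; fast-reacting enantiomer in the kinetic-resolution sense) are matched, and the migration anti to the departing oxygen (inversion), which together should give (S). Chemoselectivity over the two trisubstituted alkenes and the furan rests on the allylic hydroxyl, since Ti/t-BuOOH epoxidises only an alkene held at the metal by an allylic alkoxide, and any (S)-alcohol left from step 7 is mismatched and should lag behind, which upgrades the enantiopurity.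

Step 9
Reactants: 16 (2S)-2-[(1R,4E,8E)-11-(furan-3-yl)-1-hydroxy-4,8-dimethylundeca-4,8-dien-1-yl]-2-methylcyclobutan-1-one
Product: 17 (5S)-5-[(1R,4E,8E)-11-(furan-3-yl)-1-hydroxy-4,8-dimethylundeca-4,8-dien-1-yl]-5-methyloxolan-2-one (target)
Conditions: 30% aq H2O2, NaOH (cat.), MeOH–THF, 0 °C
Reagents that add atoms: hydrogen peroxide, OO
Why: In the Baeyer–Villiger oxidation of a strained cyclobutanone with nucleophilic hydroperoxide the quaternary carbon migrates with retention, unactivated alkenes and the furan are inert to HOO−, and retro-aldol cleavage is disfavoured because it would need a strained cyclobutanone enolate.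

Compound list
1 | furan-3-ylmethanol | OCc1ccoc1 | starting material
2 | 3-(chloromethyl)furan | ClCc1ccoc1 | intermediate
3 | geranyl chloride, (2E)-1-chloro-3,7-dimethylocta-2,6-diene | CC(C)=CCC/C(C)=C/CCl | starting material
4 | (furan-3-ylmethyl)magnesium chloride (not isolated) | Cl[Mg]Cc1ccoc1 | intermediate
5 | dendrolasin, 3-[(3E)-4,8-dimethylnona-3,7-dien-1-yl]furan | CC(C)=CCC/C(C)=C/CCc1ccoc1 | intermediate
6 | neotorreyol, (2E,6E)-9-(furan-3-yl)-2,6-dimethylnona-2,6-dien-1-ol | C/C(=C\CCc1ccoc1)CC/C=C(\C)CO | intermediate
7 | 3-[(3E,7E)-9-bromo-4,8-dimethylnona-3,7-dien-1-yl]furan | C/C(=C\CCc1ccoc1)CC/C=C(\C)CBr | intermediate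
8 | (1-ethoxycyclopropoxy)trimethylsilane | CCOC1(O[Si](C)(C)C)CC1 | starting material
9 | 3-(triphenyl-λ5-phosphanylidene)butan-2-one | CC(=O)C(C)=P(c1ccccc1)(c1ccccc1)c1ccccc1 | starting material
10 | cyclopropanone (not isolated) | O=C1CC1 | intermediate
11 | 3-cyclopropylidenebutan-2-one | CC(=O)C(C)=C1CC1 | intermediate
12 | lithium 3-cyclopropylidenebut-1-en-2-olate (not isolated) | [Li]OC(=C)C(C)=C1CC1 | intermediate
13 | (6E,10E)-2-cyclopropylidene-13-(furan-3-yl)-6,10-dimethyltrideca-6,10-dien-3-one | C/C(=C\CCc1ccoc1)CC/C=C(\C)CCC(=O)C(C)=C1CC1 | intermediate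
14 | (3R,6E,10E)-2-cyclopropylidene-13-(furan-3-yl)-6,10-dimethyltrideca-6,10-dien-3-ol | C/C(=C\CCc1ccoc1)CC/C=C(\C)CC[C@@H](O)C(C)=C1CC1 | intermediate
15 | (1R,4E,8E)-11-(furan-3-yl)-4,8-dimethyl-1-[(2R)-2-methyl-1-oxaspiro[2.2]pentan-2-yl]undeca-4,8-dien-1-ol (not isolated) | C/C(=C\CCc1ccoc1)CC/C=C(\C)CC[C@@H](O)[C@@]1(C)OC12CC2 | intermediate
16 | (2S)-2-[(1R,4E,8E)-11-(furan-3-yl)-1-hydroxy-4,8-dimethylundeca-4,8-dien-1-yl]-2-methylcyclobutan-1-one | C/C(=C\CCc1ccoc1)CC/C=C(\C)CC[C@@H](O)[C@]1(C)CCC1=O | intermediate
17 | (5S)-5-[(1R,4E,8E)-11-(furan-3-yl)-1-hydroxy-4,8-dimethylundeca-4,8-dien-1-yl]-5-methyloxolan-2-one | C/C(=C\CCc1ccoc1)CC/C=C(\C)CC[C@@H](O)[C@]1(C)CCC(=O)O1 | target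

Total step count: 9. Longest linear sequence: 8 (steps 1–4 and 6–9, from furan-3-ylmethanol); step 5 is a one-step side branch.

Steps most likely to fail

Step 8. Oxygen transfer to the crowded tetrasubstituted alkene may be slow or poorly face-selective, and ionisation running ahead of migration would erode the stereochemical fidelity. The fallback sets out from bromide 7 and comes back at cyclobutanone 16. It moves the hydroxyl onto the cyclopropane and the epoxide into the chain. Alkylation of lithioacetonitrile with 7 gives chain nitrile F1. DIBAL-H reduction gives chain aldehyde F2. Still–Gennari olefination with methyl 2-[bis(2,2,2-trifluoroethoxy)phosphoryl]propanoate (KHMDS, 18-crown-6) gives (Z)-enoate F3. A Kulinkovich cyclopropanation (EtMgBr, Ti(OiPr)4) gives (Z)-alkenylcyclopropanol F4. Hydroxyl-directed asymmetric epoxidation of this tertiary allylic alcohol (Hf(IV)–bishydroxamic acid catalyst, cumene hydroperoxide) gives epoxy cyclopropanol F5. Its Lewis-acid-induced semipinacol rearrangement of the 2,3-epoxy alcohol type (BF3·OEt2, CH2Cl2, −78 °C) shifts a cyclopropane CH2 anti to the tertiary C–O bond and gives 16. Both stereocentres then follow from one alkene geometry and one epoxide face.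

Step 6. The enolate may add in a conjugate sense to the strain-activated cyclopropylidene ketone (self-condensation), and proton transfer may lead to double alkylation. The fallback sets out from ylide 9 and bromide 7 and comes back at enone 13. Ylide 9 is metalated at the acetyl methyl group with n-BuLi (THF, −78 °C) and alkylated with 7 to give chain keto ylide F6. Wittig olefination of cyclopropanone 10, released from 8 as in step 5, then installs the cyclopropylidene unit last, under weakly acidic conditions with no enolate present.

Step 5. Olefination may be sluggish because the α-branched acyl-stabilised ylide is a weak nucleophile, so the released cyclopropanone is lost to ring opening and oligomerisation. The fallback sets out from 8 and comes back at 11. Compound 8 is olefinated with the more nucleophilic ester-stabilised ylide ethyl 2-(triphenyl-λ5-phosphanylidene)propanoate to give cyclopropylidene ester F7. Aminolysis with MeONHMe·HCl/i-PrMgCl gives Weinreb amide F8, and addition of MeMgBr gives 11.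

Further compounds
F1 | step 8 | chain nitrile, (4E,8E)-11-(furan-3-yl)-4,8-dimethylundeca-4,8-dienenitrile | C/C(=C\CCc1ccoc1)CC/C=C(\C)CCC#N
F2 | step 8 | chain aldehyde, (4E,8E)-11-(furan-3-yl)-4,8-dimethylundeca-4,8-dienal | C/C(=C\CCc1ccoc1)CC/C=C(\C)CCC=O
F3 | step 8 | (Z)-enoate, methyl (2Z,6E,10E)-13-(furan-3-yl)-2,6,10-trimethyltrideca-2,6,10-trienoate | C/C(=C\CCc1ccoc1)CC/C=C(\C)CC/C=C(/C)C(=O)OC
F4 | step 8 | (Z)-alkenylcyclopropanol, 1-[(2Z,6E,10E)-13-(furan-3-yl)-6,10-dimethyltrideca-2,6,10-trien-2-yl]cyclopropan-1-ol | C/C(=C\CCc1ccoc1)CC/C=C(\C)CC/C=C(/C)C1(O)CC1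
F5 | step 8 | epoxy cyclopropanol, 1-[(2R,3R)-3-[(3E,7E)-10-(furan-3-yl)-3,7-dimethyldeca-3,7-dien-1-yl]-2-methyloxiran-2-yl]cyclopropan-1-ol | C/C(=C\CCc1ccoc1)CC/C=C(\C)CC[C@H]1O[C@@]1(C)C2(O)CC2
F6 | step 6 | chain keto ylide, (6E,10E)-13-(furan-3-yl)-6,10-dimethyl-2-(triphenyl-λ5-phosphanylidene)trideca-6,10-dien-3-one | C/C(=C\CCc1ccoc1)CC/C=C(\C)CCC(=O)C(C)=P(c1ccccc1)(c1ccccc1)c1ccccc1
F7 | step 5 | cyclopropylidene ester, ethyl 2-cyclopropylidenepropanoate | CCOC(=O)C(C)=C1CC1
F8 | step 5 | Weinreb amide, 2-cyclopropylidene-N-methoxy-N-methylpropanamide | CON(C)C(=O)C(C)=C1CC1
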